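The chromone is cut back to an open-chain 1,3-diketone on a symmetric 2,6-dihydroxy-4-methoxyphenyl ketone, and that benzene ring is unfolded at C4a–C5 into a 4-methoxy-2-pyranone carrying a 2,4-dioxoalkyl arm at its 6-position, a stable, already O-methylated stand-in for a pentaketide ester. In one operation magnesium methoxide opens the lactone and a Claisen closure builds ring A (C4a, C5, C6, C7, C8, C8a). The step exploits the phloroglucinol pattern of ring A: C5, C7 and C8a each bear oxygen, C4a bears acyl carbon C4, and the C7 oxygen alone is methylated, which leaves two equivalent free phenols that need no differentiation.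

Key step: step 4

Remark: atom labels (C2 to C8a) follow the chromone numbering of the target throughout, and the target has no stereocenter. The side chain has 33 carbons, so the acyl donor is a C34 ester; it is assembled directly as the methyl ester from C22 and C12 pieces, with methyl 12-bromododecanoate taken as a catalogue compound. The 2,4-dioxoalkyl arm of the pyranone is left unprotected on purpose, because as a magnesium chelate it protects itself in the key step.

Step 1
Reactants: 1 4-methoxy-6-methyl-2H-pyran-2-one; 2 N-methoxy-N-methylacetamide
Product: 4 4-methoxy-6-(2-oxopropyl)-2H-pyran-2-one, via 6-(lithiomethyl)-4-methoxy-2H-pyran-2-one 3 (not isolated)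
Conditions: LiN(iPr)2 (1.1 equiv), THF, −78 °C; then 2, −78 → −20 °C; cold 1 M HCl
Reagents that add atoms: none
Why: LiN(iPr)2 should deprotonate the C6 methyl group (lateral lithiation at the vinylogous α-position of the pyranone), and the dienolate adds to the Weinreb amide to give a chelated tetrahedral adduct that releases the ketone only on work-up (Weinreb ketone synthesis), which prevents both double acylation and quenching of the anion by the acidic product.

Step 2
Reactants: 5 1-bromodocosane; 6 methyl 12-bromododecanoate
Product: 8 methyl tetratriacontanoate, via docosylmagnesium bromide 7 (not isolated)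
Conditions: Mg, THF, 45 °C; then added warm to 6, Li2CuCl4 (3 mol %), N-methylpyrrolidinone (4 equiv), THF, 20 °C; aq. NH4Cl
Reagents that add atoms: none
Why: Copper-catalysed alkyl–alkyl cross-coupling of a primary Grignard reagent with a primary bromide (Li2CuCl4 catalysis, N-methylpyrrolidinone as cosolvent) is far faster than addition of the Grignard reagent to a methyl ester, so the C22 and C12 chains should join directly to the C34 ester.

Step 3
Reactants: 4 4-methoxy-6-(2-oxopropyl)-2H-pyran-2-one; 8 methyl tetratriacontanoate
Product: 10 6-(2,4-dioxoheptatriacontyl)-4-methoxy-2H-pyran-2-one, via dilithium 1-(4-methoxy-2-oxo-2H-pyran-6-yl)-2-oxopropane-1,3-diide 9 (not isolated)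
Conditions: 4 (2.2 equiv), LiN(iPr)2 (4.4 equiv), THF, −78 → 0 °C; then 8 (1 equiv) as a warm THF solution, 0 → 25 °C; AcOH, then water
Reagents that add atoms: none
Why: Two equivalents of LiN(iPr)2 should turn 4 into its 1,3-dianion, which is acylated at the terminal, more basic carbon by the ester in a Claisen condensation (γ-acylation of a 1,3-dicarbonyl dianion), the second equivalent of dianion taking up the acidic proton of the new 1,3-diketone so that the valuable ester is fully used.

Step 4
Reactants: 10 6-(2,4-dioxoheptatriacontyl)-4-methoxy-2H-pyran-2-one
Product: 12 1-(2,6-dihydroxy-4-methoxyphenyl)hexatriacontane-1,3-dione, via methyl (2E)-3-methoxy-5,7,9-trioxodotetracont-2-enoate 11 (not isolated)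
Conditions: Mg(OMe)2 (8 equiv), MeOH–THF, reflux, N2; then cold 1 M HCl
Reagents that add atoms: none
Why: Ring opening by methoxide at the lactone carbonyl (C5) unmasks triketo ester 11 as its magnesium chelate, and because the C6=C7 double bond is inherited from the ring, ester carbon C5 and the C8 methylene remain cis and the chain stays pre-folded; C4a, activated by both the C8a and the C4 carbonyl, then adds to the ester carbonyl, methoxide leaves, and enolisation of the resulting cyclohexenedione gives benzene ring A. The closest known reaction type is the magnesium alkoxide-mediated Claisen (Dieckmann-type) recyclisation of 6-(2-oxoalkyl)-4-alkoxy-2-pyranones to 2-acyl-5-alkoxyresorcinols, here applied to a substrate that carries one more ketone in the side chain. Ring A closes in the 6-exo-trig mode with formation of the C4a–C5 bond. No stereocenter is created. The step needs Claisen folding in preference to the aldol closures C6→C4 and C8→C2, to addition–elimination of C3 at C7 and to O-cyclisation to a 4-pyranone: C6 is held as the vinylic α-carbon of the β-methoxy enoate, C7 is a deactivated vinylogous carbonate position, and magnesium chelation keeps C8a, C4 and C2 as poorly electrophilic enolates, so the ester C5 is the one carbonyl left for the one carbanion, C4a, that can reach it through a six-membered transition state. Aromatisation to the chelated magnesium phenoxide should make the closure irreversible.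

Step 5
Reactants: 12 1-(2,6-dihydroxy-4-methoxyphenyl)hexatriacontane-1,3-dione
Product: 13 5-hydroxy-7-methoxy-2-tritriacontyl-4H-chromen-4-one
Conditions: p-TsOH·H2O (cat.), toluene, reflux, Dean–Stark
Reagents that add atoms: none
Why: Acid-catalysed cyclodehydration of an o-hydroxyaryl 1,3-diketone (the closing stage of the Baker–Venkataraman chromone synthesis) should proceed by addition of a phenol oxygen to the C2 carbonyl and loss of water, and since the two phenols of 12 are related by symmetry only one chromone can form, its remaining C5 hydroxyl being held by a hydrogen bond to the C4 carbonyl.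

Compound list
1 | 4-methoxy-6-methyl-2H-pyran-2-one | COc1cc(=O)oc(C)c1 | starting material
2 | N-methoxy-N-methylacetamide | CON(C)C(C)=O | starting material
3 | 6-(lithiomethyl)-4-methoxy-2H-pyran-2-one (formed in the flask) | [Li]Cc1cc(OC)cc(=O)o1 | intermediate
4 | 4-methoxy-6-(2-oxopropyl)-2H-pyran-2-one | COc1cc(=O)oc(CC(C)=O)c1 | intermediate
5 | 1-bromodocosane | CCCCCCCCCCCCCCCCCCCCCCBr | starting material
6 | methyl 12-bromododecanoate | COC(=O)CCCCCCCCCCCBr | starting material
7 | docosylmagnesium bromide (formed in the flask) | CCCCCCCCCCCCCCCCCCCCCC[Mg]Br | intermediate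
8 | methyl tetratriacontanoate | COC(=O)CCCCCCCCCCCCCCCCCCCCCCCCCCCCCCCCC | intermediate
9 | dilithium 1-(4-methoxy-2-oxo-2H-pyran-6-yl)-2-oxopropane-1,3-diide (dianion of 4, formed in the flask) | [Li+].[Li+].[CH2-]C(=O)[CH-]c1cc(OC)cc(=O)o1 | intermediate
10 | 6-(2,4-dioxoheptatriacontyl)-4-methoxy-2H-pyran-2-one | COc1cc(=O)oc(CC(=O)CC(=O)CCCCCCCCCCCCCCCCCCCCCCCCCCCCCCCCC)c1 | intermediate
11 | methyl (2E)-3-methoxy-5,7,9-trioxodotetracont-2-enoate (ring-opened ester, present as its magnesium chelate, formed in the flask) | COC(=O)/C=C(/OC)CC(=O)CC(=O)CC(=O)CCCCCCCCCCCCCCCCCCCCCCCCCCCCCCCCC | intermediate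
12 | 1-(2,6-dihydroxy-4-methoxyphenyl)hexatriacontane-1,3-dione | COc1cc(O)c(C(=O)CC(=O)CCCCCCCCCCCCCCCCCCCCCCCCCCCCCCCCC)c(O)c1 | intermediate
13 | 5-hydroxy-7-methoxy-2-tritriacontyl-4H-chromen-4-one | CCCCCCCCCCCCCCCCCCCCCCCCCCCCCCCCCc1cc(=O)c2c(O)cc(OC)cc2o1 | target

Total step count: 5
Longest linear sequence: 4 steps (step 1 or step 2, then steps 3, 4 and 5)

Steps most likely to fail

Step 4 (key step). The opened chain may fold in the wrong mode (aldol-type closure between C6 and C4 or between C8 and C2, or addition–elimination of C3 at C7), the triketone array may close through oxygen to a 4-pyranone, or ring opening may stall because the C33 substrate stays out of solution. The fallback sets out from ester 8 and comes back to the route at target 13. Commercial 1-(2,6-dihydroxy-4-methoxyphenyl)ethanone is protected with NaH and MOMCl in DMF to give 1-[4-methoxy-2,6-bis(methoxymethoxy)phenyl]ethanone F1. The enolate of F1 (LiN(SiMe3)2 in THF, or NaH in refluxing THF) is acylated by 8 in a crossed Claisen condensation to give 1-[4-methoxy-2,6-bis(methoxymethoxy)phenyl]hexatriacontane-1,3-dione F2. HCl in MeOH–THF at reflux should then remove both acetals and close the pyranone in the same flask to give 13.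

Step 3. Proton transfer from the newly formed diketone, or from the α-position of the ester, may quench the dianion faster than acylation proceeds, and the waxy ester may precipitate before it reacts, so that conversion stalls. The fallback sets out from ester 8 and comes back at 10. Ester 8 is converted with Me2AlN(OMe)Me (from AlMe3 and MeNHOMe·HCl) in warm toluene into N-methoxy-N-methyltetratriacontanamide F3. Dianion 9 adds to F3 to give a chelated tetrahedral adduct that can neither transfer a proton nor be acylated again, and that releases 10 only on mildly acidic work-up, so one equivalent of dianion should suffice.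

Step 2. The Grignard reagent may add to the ester carbonyl instead of coupling, may homocouple while it is formed, or may crystallise from THF before it is transferred. The fallback sets out from 5 (through Grignard reagent 7) and comes back at 8. Commercial 12-bromododecanoic acid is deprotonated with MeMgCl in THF at −20 °C to chloromagnesium 12-bromododecanoate F4, which offers no electrophilic carbonyl. Reagent 7 and Li2CuCl4 (cat.) couple with F4 to give, after acidification, tetratriacontanoic acid F5, which is recrystallised and converted by Fischer esterification (MeOH, H2SO4 cat., toluene, reflux) into 8.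

Further compounds
F1 | step 4 | 1-[4-methoxy-2,6-bis(methoxymethoxy)phenyl]ethanone | CC(=O)c1c(OCOC)cc(OC)cc1OCOC
F2 | step 4 | 1-[4-methoxy-2,6-bis(methoxymethoxy)phenyl]hexatriacontane-1,3-dione | COCOc1cc(OC)cc(OCOC)c1C(=O)CC(=O)CCCCCCCCCCCCCCCCCCCCCCCCCCCCCCCCC
F3 | step 3 | N-methoxy-N-methyltetratriacontanamide | CON(C)C(=O)CCCCCCCCCCCCCCCCCCCCCCCCCCCCCCCCC
F4 | step 2 | chloromagnesium 12-bromododecanoate | [Mg+2].[Cl-].[O-]C(=O)CCCCCCCCCCCBr
F5 | step 2 | tetratriacontanoic acid | OC(=O)CCCCCCCCCCCCCCCCCCCCCCCCCCCCCCCCC
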